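The ratio of impurity to free catalyst is 0.150 in south and 0.600 in south-west, and I start from it because the bench rule for a poison is that one impurity takes one catalyst. Even in south-west there is less impurity than catalyst, so the impurity is the limiting reagent of that titration.

| flask | starting material | second substrate | free catalyst | impurity | remark | time |
|---|---|---|---|---|---|---|
| gamma | 0.96 M | 0.96 M | 54 mM | 11 mM | run made earlier |  |
| alpha | 0.96 M | 0.96 M | 54 mM | 31 mM | run made earlier |  |
| epsilon | 0.96 M | 0.55 M | 54 mM | 12 mM | run made earlier |  |
| north-east | 0.96 M | 0.250 M | 54 mM | 25 mM |  | 3.0 min |
| south-east | 0.96 M | 0.960 M | 40 mM | 8.0 mM |  | 3.0 min |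
| south | 0.50 M | 0.960 M | 80 mM | 12 mM |  | 3.0 min |
| south-west | 0.96 M | 0.960 M | 20 mM | 12 mM |  | 3.0 min |
| north-west | 0.96 M | 0.960 M | 54 mM | 12 mM |  | 3.0 min |

- gamma (time / s: target / %): 25.0: 19.9; 50.0: 30.7; 60.0: 32.4; 90.0: 37.4
- alpha (time / s: target / %): 12.0: 9.6; 30.0: 14.2; 60.0: 20.1; 90.0: 25.6
- epsilon (time / s: target / %): 25.0: 21.8; 50.0: 35.6; 60.0: 37.6; 90.0: 42.4

(each reading ± 1 percentage point)

- what was read earlier has a scatter of 1 percentage point, one standard deviation
- no earlier run changes the charge of free catalyst; that part of a forecast is a guess

1. the flasks by amount of target, in percent of the starting material charged, highest first, at 3.0 min (north-east / south-east / south / south-west / north-west)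
2. the amount of target, in percent of the starting material charged of the flask you put first, at 3.0 min
3. the amount of target, in percent of the starting material charged of the flask you put last, at 3.0 min

The rule gives, as c(free catalyst) − c(impurity):

gamma 43.0 mM, alpha 23.0 mM, epsilon 42.0 mM

south 68.0 mM, north-west 42.0 mM, south-east 32.0 mM, north-east 29.0 mM, south-west 8.00 mM

I call this difference the live catalyst. No earlier run changes the catalyst charge, so using it across charges is my guess.

Alpha against gamma tests the rule. The live ratio is 0.535, while the target ratio read at 90.0 s is 0.684, so these two runs fall in the order of their live catalyst, but their target is not proportional to it.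

Epsilon shows its border. With 42.0 mM against 43.0 mM in gamma, the live ratio is 0.977, yet at a second-substrate ratio to gamma of 0.573 the target ratio read at 90.0 s is 1.13. Epsilon reads more target than gamma, by more than the scatter, so live catalyst does not account for the difference between these two runs.

North-east, at a second-substrate ratio to gamma of 0.260, lies past that border. Its live ratio to south-east is 0.906, and if I carry epsilon's gain over unchanged, which is only my estimate, that becomes 1.03. I therefore put north-east level with south-east or above it, and I do not place it further. By live catalyst, south comes first and south-west last.

The forecast gives south > north-west > south-east > north-east > south-west, with 80% at the top and 12% at the bottom. On north-east it says: “North-east is capped by stoichiometry at 26%”. That puts north-east below south-east, where my reckoning differs.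

The flasks give south > north-east > north-west > south-east > south-west, with 56.5% in south, 18.6% in south-west and 53.1% in north-east.

    catalyst intermediate B → spent catalyst A (k = 3.30 × 10⁻⁴ /s)
    free catalyst + impurity → spent catalyst B (k = 15.0 /M/s)
    catalyst intermediate A ⇌ free catalyst + target (K = 1.10 M, k = 0.700 /s)
    catalyst intermediate B → free catalyst + second product (k = 0.0200 /s)
    second substrate + free catalyst ⇌ catalyst intermediate B (K = 57.0 /M, k = 0.0700 /M/s)
    starting material + free catalyst ⇌ catalyst intermediate A (K = 1.30 /M, k = 1.70 /M/s)

The neighbour is south with 0.020 M of free catalyst and its impurity unchanged. The same reckoning gives it 8.00 mM of live catalyst against 68.0 mM in south, and it puts 60.0% of the catalyst charged with the impurity. At 3.00 min that neighbour holds 59.9% of its catalyst as spent catalyst B. Its target stands at 19.7% against 56.5% in south, with 80% of its starting material still there, unbound.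

The runs were computed for substances that don't exist.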